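The 1,3-diol C1(OH)–C2(H)–C3H2OH, with C1 benzylic to guaiacyl ring A and C2 carrying syringyl ring B, is treated as a ring-opened trans-4,5-diaryl-1,3-dioxane in which C3 and the acetal carbon both stem from formaldehyde. An enantioselective Prins annulation of an (E)-stilbene with two formaldehyde units, run under a confined chiral Brønsted acid, makes C2–C3, C1–O and one O–CH2 acetal bond, closes the dioxane and sets both stereocentres at once. Its substrate is the (E)-stilbene whose ring A para-oxygen is a benzyl ether (the donor that places the cation at C1) and whose ring B para-oxygen is an acetate; the benzyl group is traded for acetate before the acetal is cleaved.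

Key step: step 4

Remarks on the chemistry
- Locants: C1, C2 and C3 are the propane carbons of the target. In the dioxane they are C4, C5 and C6; O3 sits on C1 and O1 on C3. The target is (1S,2S), which corresponds to the (4S,5S) trans-dioxane.
- Assumption: the sense of induction of a confined acid on a 1,2-diaryl alkene cannot be predicted. The catalyst antipode that adds to the Si face of both alkene carbons is to be identified in a first run.
- Protecting groups: ring A needs an ether donor only for step 4. A para-alkoxybenzylic C–O bond is cleaved by boron halides about as readily as an acetal, so the benzyl ether is replaced by an acetate (steps 5 and 6) before the acetal is opened. This also keeps hydrogenolysis away from the free benzylic alcohol.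

Step 1
Reactants: 1 2-methoxy-4-vinylphenol; 2 benzyl bromide
Product: 3 1-(benzyloxy)-4-ethenyl-2-methoxybenzene
Conditions: BnBr, K2CO3, DMF, rt (trace BHT)
Reagents that add atoms: benzyl bromide, BrCc1ccccc1
Why: Williamson etherification, in which the phenoxide formed with K2CO3 displaces bromide from the benzylic halide by SN2, while room temperature and a radical inhibitor keep the styrene from polymerising.

Step 2
Reactants: 4 4-bromo-2,6-dimethoxyphenol; 5 acetic anhydride
Product: 6 4-bromo-2,6-dimethoxyphenyl acetate
Conditions: Ac2O, pyridine, DMAP (cat.), CH2Cl2, 0 °C to rt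
Reagents that add atoms: acetic anhydride, CC(=O)OC(C)=O
Why: DMAP-catalysed O-acylation of the hindered phenol, which makes ring B's para-oxygen a weak donor and an electron-withdrawing meta substituent for the ring positions next to the future alkene, the aryl bromide being untouched.

Step 3
Reactants: 3 1-(benzyloxy)-4-ethenyl-2-methoxybenzene; 6 4-bromo-2,6-dimethoxyphenyl acetate
Product: 7 4-[(E)-2-(4-benzyloxy-3-methoxyphenyl)ethenyl]-2,6-dimethoxyphenyl acetate
Conditions: Pd(OAc)2 (3 mol%), P(o-tol)3 (6 mol%), Et3N, DMF, 100 °C
Reagents that add atoms: none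
Why: Mizoroki–Heck reaction, in which the aryl bromide adds oxidatively to zerovalent palladium formed in situ, the aryl group is delivered to the terminal carbon of the styrene and syn β-hydride elimination releases the E stilbene, the amine base leaving the aryl acetate intact.

Step 4
Reactants: 7 4-[(E)-2-(4-benzyloxy-3-methoxyphenyl)ethenyl]-2,6-dimethoxyphenyl acetate; 8 paraformaldehyde
Product: 9 (4S,5S)-4-(4-benzyloxy-3-methoxyphenyl)-5-(4-acetoxy-3,5-dimethoxyphenyl)-1,3-dioxane (trans)
Conditions: (CH2O)n (6 equiv as CH2O), confined chiral imino-imidodiphosphoric acid (5 mol%, BINOL-derived, N-triflyl), cyclohexane/CHCl3, 0 °C to rt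
Reagents that add atoms: formaldehyde (two molecules), C=O
Why: Proposed new method: the chiral acid depolymerises paraformaldehyde and protonates a formaldehyde hemiformal, whose electrophilic CH2 is attacked by alkene carbon C2 while the hemiformal oxygen collapses onto the developing C1 benzylic cation inside the chiral ion pair, so that C2–C3, one O–CH2 acetal bond and C1–O form in one catalytic event. The closest known reaction type is the confined-acid-catalysed asymmetric Prins reaction of styrenes with paraformaldehyde to 4-aryl-1,3-dioxanes, together with the classical racemic Prins dioxane synthesis from 1-arylpropenes; a 1,2-diaryl alkene is the untested element. The 1,3-dioxane closes by cation–oxygen collapse through a six-membered chair, formally a strongly asynchronous (4+2) addition delivered suprafacially across the alkene. C5 (target C2) is set by the alkene face that the catalyst pocket leaves open, here the Si face at both carbons, and C4 (target C1) follows from suprafacial delivery to the E alkene, the trans-diequatorial dioxane also being the thermodynamic outcome should the cation live long enough to rotate. The step needs regioselectivity (carbon to C2, oxygen to C1), which the para-benzyloxy group of ring A secures by stabilising charge at C1, whereas ring B has only a para-acetoxy group twisted between two methoxy groups; the same acetate, meta to the free ring B positions, lowers their tendency to be hydroxymethylated.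

Step 5
Reactants: 9 (4S,5S)-4-(4-benzyloxy-3-methoxyphenyl)-5-(4-acetoxy-3,5-dimethoxyphenyl)-1,3-dioxane
Product: 10 (4S,5S)-5-(4-acetoxy-3,5-dimethoxyphenyl)-4-(4-hydroxy-3-methoxyphenyl)-1,3-dioxane
Conditions: H2 (1 atm), 10% Pd/C, EtOAc, rt
Reagents that add atoms: none
Why: Catalytic hydrogenolysis, in which the O-benzyl aryl ether should be cleaved far faster than the secondary benzylic ring C–O bond under neutral aprotic conditions when the reaction is stopped at one equivalent of H2, neither stereocentre being touched.

Step 6
Reactants: 10 (4S,5S)-5-(4-acetoxy-3,5-dimethoxyphenyl)-4-(4-hydroxy-3-methoxyphenyl)-1,3-dioxane; 5 acetic anhydride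
Product: 11 (4S,5S)-4-(4-acetoxy-3-methoxyphenyl)-5-(4-acetoxy-3,5-dimethoxyphenyl)-1,3-dioxane
Conditions: Ac2O, pyridine, CH2Cl2, 0 °C to rt
Reagents that add atoms: acetic anhydride, CC(=O)OC(C)=O
Why: Pyridine-mediated O-acetylation of the phenol, done so that ring A no longer carries a para donor and the benzylic C4–O3 bond is not the weakest point when the acetal meets a Lewis acid.

Step 7
Reactants: 11 (4S,5S)-4-(4-acetoxy-3-methoxyphenyl)-5-(4-acetoxy-3,5-dimethoxyphenyl)-1,3-dioxane
Product: 13 (1S,2S)-1-(4-acetoxy-3-methoxyphenyl)-2-(4-acetoxy-3,5-dimethoxyphenyl)propane-1,3-diol, via bromomethyl ether dimethylborinate 12 (not isolated)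
Conditions: Me2BBr (3 equiv), CH2Cl2, -78 °C; then sat. aq. NaHCO3, THF, 0 °C
Reagents that add atoms: none
Why: Boron bromide cleavage of a formaldehyde acetal, in which Me2BBr coordinates the less hindered O1 and delivers bromide to the acetal carbon, and bicarbonate then hydrolyses the bromomethyl ether and the borinate to the diol with loss of formaldehyde; only O–CH2 bonds break, so C1 and C2 keep their configuration, and aryl acetates and methyl ethers should be inert at this temperature.

Step 8
Reactants: 13 (1S,2S)-1-(4-acetoxy-3-methoxyphenyl)-2-(4-acetoxy-3,5-dimethoxyphenyl)propane-1,3-diol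
Product: 14 (1S,2S)-1-(4-hydroxy-3-methoxyphenyl)-2-(4-hydroxy-3,5-dimethoxyphenyl)propane-1,3-diol
Conditions: K2CO3 (0.2 equiv), MeOH, 0 °C; then pH 7 phosphate buffer
Reagents that add atoms: none
Why: Base-catalysed transesterification of the two aryl acetates, the most reactive groups present; at 0 °C with a buffered quench the para-hydroxybenzylic alcohol should not ionise to a quinone methide, so no stereocentre is disturbed.

Compound list
1 | 2-methoxy-4-vinylphenol | COc1cc(C=C)ccc1O | starting material
2 | benzyl bromide | BrCc1ccccc1 | starting material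
3 | 1-(benzyloxy)-4-ethenyl-2-methoxybenzene | COc1cc(C=C)ccc1OCc1ccccc1 | intermediate
4 | 4-bromo-2,6-dimethoxyphenol | COc1cc(Br)cc(OC)c1O | starting material
5 | acetic anhydride | CC(=O)OC(C)=O | starting material
6 | 4-bromo-2,6-dimethoxyphenyl acetate | COc1cc(Br)cc(OC)c1OC(C)=O | intermediate
7 | 4-[(E)-2-(4-benzyloxy-3-methoxyphenyl)ethenyl]-2,6-dimethoxyphenyl acetate | COc1cc(/C=C/c2cc(OC)c(OC(C)=O)c(OC)c2)ccc1OCc1ccccc1 | intermediate
8 | paraformaldehyde (polymeric formaldehyde, drawn as the monomer) | C=O | starting material
9 | (4S,5S)-4-(4-benzyloxy-3-methoxyphenyl)-5-(4-acetoxy-3,5-dimethoxyphenyl)-1,3-dioxane (trans) | COc1cc([C@H]2OCOC[C@@H]2c2cc(OC)c(OC(C)=O)c(OC)c2)ccc1OCc1ccccc1 | intermediate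
10 | (4S,5S)-5-(4-acetoxy-3,5-dimethoxyphenyl)-4-(4-hydroxy-3-methoxyphenyl)-1,3-dioxane (trans) | COc1cc([C@H]2OCOC[C@@H]2c2cc(OC)c(OC(C)=O)c(OC)c2)ccc1O | intermediate
11 | (4S,5S)-4-(4-acetoxy-3-methoxyphenyl)-5-(4-acetoxy-3,5-dimethoxyphenyl)-1,3-dioxane (trans) | COc1cc([C@H]2OCOC[C@@H]2c2cc(OC)c(OC(C)=O)c(OC)c2)ccc1OC(C)=O | intermediate
12 | (1S,2S)-1-(4-acetoxy-3-methoxyphenyl)-2-(4-acetoxy-3,5-dimethoxyphenyl)propane-1,3-diol as its C1-O-bromomethyl ether and C3-O-dimethylborinate | COc1cc([C@@H](OCBr)[C@H](COB(C)C)c2cc(OC)c(OC(C)=O)c(OC)c2)ccc1OC(C)=O | intermediate (not isolated)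
13 | (1S,2S)-1-(4-acetoxy-3-methoxyphenyl)-2-(4-acetoxy-3,5-dimethoxyphenyl)propane-1,3-diol | COc1cc([C@@H](O)[C@H](CO)c2cc(OC)c(OC(C)=O)c(OC)c2)ccc1OC(C)=O | intermediate
14 | (1S,2S)-1-(4-hydroxy-3-methoxyphenyl)-2-(4-hydroxy-3,5-dimethoxyphenyl)propane-1,3-diol (CNP0148667.1) | COc1cc([C@@H](O)[C@H](CO)c2cc(OC)c(O)c(OC)c2)ccc1O | target

Total step count: 8
Longest linear sequence: 7 steps (steps 1, 3, 4, 5, 6, 7, 8 from compound 1); step 2 is a one-step side branch.

Steps most likely to fail

Step 4. The diaryl alkene is much larger than a styrene, so it may turn over slowly in the confined pocket or be discriminated poorly between its two faces. Protonated formaldehyde may also attack the electron-rich arene carbons instead of the alkene. The fallback gives up catalyst control and uses known chemistry. Starting from 7, the classical Prins dioxane synthesis of aryl-conjugated alkenes is run with an achiral acid (paraformaldehyde, Tf2NH 5 mol%, CH2Cl2, 0 °C). Because the closure is suprafacial and the diequatorial ring is favoured, this should give the racemic trans-dioxane. That racemate is 9 mixed with its mirror image, (4R,5R)-4-(4-benzyloxy-3-methoxyphenyl)-5-(4-acetoxy-3,5-dimethoxyphenyl)-1,3-dioxane F1. Preparative chromatography on a chiral stationary phase then separates the antipodes, and the route is rejoined at 9.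

Step 7. The Lewis acid may ionise the benzylic C4–O3 bond instead of the acetal O–CH2 bond, which would erode configuration at C1. The halomethyl ether may also alkylate the activated ring B position ortho to the side chain. The fallback replaces the free boron halide by a base-buffered silyl triflate opening that traps the acetal carbon on nitrogen. Starting from 11, TMSOTf and 2,2'-bipyridyl in CH2Cl2 at 0 °C should open the acetal to 1-({[(1S,2S)-1-(4-acetoxy-3-methoxyphenyl)-2-(4-acetoxy-3,5-dimethoxyphenyl)-3-(trimethylsilyloxy)propyl]oxy}methyl)-2-(pyridin-2-yl)pyridinium triflate F2 (or its regioisomer with the two oxygen substituents exchanged, which converges). Water and aqueous NaHCO3 then hydrolyse the pyridinium hemiaminal ether and the silyl ether, and the route is rejoined at 13.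

Step 3. The electron-rich styrene may polymerise at the temperature that the electron-rich aryl bromide needs for oxidative addition. Some branched 1,1-diaryl alkene may form by insertion with the opposite regiochemistry, and the acetate may be partly lost. The fallback fixes the alkene geometry before the aryl–vinyl bond is made. Starting from 3, cross-metathesis with pinacol vinylboronate (second-generation Grubbs catalyst (H2IMes)(PCy3)Cl2Ru=CHPh, CH2Cl2, 40 °C) should give (E)-2-[2-(4-benzyloxy-3-methoxyphenyl)ethenyl]-4,4,5,5-tetramethyl-1,3,2-dioxaborolane F3. Suzuki–Miyaura coupling of this boronate with 6 (PdCl2(dppf), K3PO4, 1,4-dioxane with a little water, 60 °C) proceeds with retention of alkene geometry, and the route is rejoined at 7.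

Further compounds
F1 | step 4 | (4R,5R)-4-(4-benzyloxy-3-methoxyphenyl)-5-(4-acetoxy-3,5-dimethoxyphenyl)-1,3-dioxane | COc1cc([C@@H]2OCOC[C@H]2c2cc(OC)c(OC(C)=O)c(OC)c2)ccc1OCc1ccccc1
F2 | step 7 | 1-({[(1S,2S)-1-(4-acetoxy-3-methoxyphenyl)-2-(4-acetoxy-3,5-dimethoxyphenyl)-3-(trimethylsilyloxy)propyl]oxy}methyl)-2-(pyridin-2-yl)pyridinium triflate | COc1cc([C@@H](OC[n+]3ccccc3-c3ccccn3)[C@H](CO[Si](C)(C)C)c2cc(OC)c(OC(C)=O)c(OC)c2)ccc1OC(C)=O.[O-]S(=O)(=O)C(F)(F)F
F3 | step 3 | (E)-2-[2-(4-benzyloxy-3-methoxyphenyl)ethenyl]-4,4,5,5-tetramethyl-1,3,2-dioxaborolane | COc1cc(/C=C/B2OC(C)(C)C(C)(C)O2)ccc1OCc1ccccc1
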